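**Retrosynthetic overview**
1. 12 ⇒ axial alcohol 8 + Meldrum's acid 9 + 4-hydroxybenzaldehyde 10. The coumarate is grown on the hindered oxygen, so the phenol needs no protection.
2. 8 ⇒ equatorial epimer 6 through ketone 7. Hydride arrives from the α face because the axial C10 methyl closes the β face.
3. 6 ⇒ (E,E)-germacradienol 5 by proton-triggered transannular C5–C10 closure. This second ring event turns the ten-membered ring into rings A and B and sets C5 and C10.
4. 5 ⇒ 4 ⇒ acyclic chloro-enal 3 by enantioselective allylchromium closure of C6–C7 (farnesyl C1–C10). This first ring event sets C7 and, provisionally, C6.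
5. 3 ⇒ (2E,6E)-farnesol 1. The order of events is farnesyl → germacrane → eudesmane.

Numbering: germacrane/eudesmane numbering is used throughout. C6 is the carbinol carbon, C7 carries the isopropyl group, and C5/C10 are the ring fusion. The target read from the SMILES is 6β-[(E)-p-coumaroyloxy]eudesm-3-ene, (5R,6R,7S,10R), with 5α-H, 7β-isopropyl and 10β-CH3.

Assumption: the (S)-valinol-derived chromium ligand is taken to deliver Si-face attack on the enal; if the first run gives ent-4, the ligand from (R)-valinol is used and nothing else changes.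

**Step 1**
Reactants: 1 (2E,6E)-farnesol
Product: 2 (2E,6E)-farnesal
Conditions: activated MnO2 (15 equiv), CH2Cl2, 23 °C, 3 h
Reagents that add atoms: none
Why: Heterogeneous allylic alcohol oxidation with MnO2 stops at the enal and leaves the 2E geometry and both isolated olefins untouched; no stereocentre is formed.

**Step 2**
Reactants: 2 (2E,6E)-farnesal
Product: 3 (2E,6E)-10-chloro-3,7,11-trimethyldodeca-2,6,11-trienal (racemic at C10)
Conditions: NCS (1.0 equiv), PhSeCl (10 mol %), CH2Cl2, 23 °C, stopped at about 70% conversion, 2 recycled
Reagents that add atoms: N-chlorosuccinimide, O=C1CCC(=O)N1Cl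
Why: In this selenium-catalysed ene-type allylic chlorination with double-bond shift the enal olefin is too electron-poor and the internal olefin is flanked by two chains, so the terminal isopropylidene reacts first; the new C10 centre is racemic and is erased in step 3.

**Step 3**
Reactants: 3 (2E,6E)-10-chloro-3,7,11-trimethyldodeca-2,6,11-trienal
Product: 4 (6R,7S)-germacra-1(10)E,4E,11-trien-6α-ol = (1R,2E,6E,10S)-3,7-dimethyl-10-(prop-1-en-2-yl)cyclodeca-2,6-dien-1-ol
Conditions: CrCl2 (20 mol %), (S)-N-[2-(4-isopropyl-4,5-dihydrooxazol-2-yl)-6-methylphenyl]methanesulfonamide (22 mol %), Et3N (22 mol %), Mn powder (3 equiv), Cp2ZrCl2 (1.1 equiv), LiCl (2 equiv), THF–MeCN, 23 °C; 3 added by syringe pump over 24 h (final 5 mM); aq NaHCO3 work-up; Et3N-deactivated silica, kept below 30 °C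
Reagents that add atoms: none
Why: Proposed new method: ligand-controlled intramolecular Nozaki–Hiyama–Kishi allylation, in which two single-electron transfers from divalent chromium turn the allylic chloride into a σ-allyl complex of trivalent chromium that settles in its E form and adds through its γ-carbon (farnesyl C10) to the enal carbonyl (farnesyl C1) in a closed chair transition state with both chain ends equatorial, giving the anti pair 6α-OH/7β-isopropenyl with both E olefins kept, while the oxazoline–sulfonamide on chromium selects the Si face of the aldehyde, slow addition keeps 3 dilute with the catalyst concentrated, and Mn/Cp2ZrCl2 turn chromium over; the closest known chemistry is the racemic CrCl2 closure of 12-halofarnesal-type aldehydes to (E,E)-germacradienols and the catalytic asymmetric intermolecular chromium allylation of aldehydes.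

**Step 4**
Reactants: 4 (6R,7S)-germacra-1(10)E,4E,11-trien-6α-ol
Product: 6 eudesm-3-en-6α-ol (5R,6S,7S,10R), via germacra-1(10),4-dien-6α-ol 5 (not isolated)
Conditions: RhCl(PPh3)3 (5 mol %), H2 (1 atm), toluene, 23 °C, stopped at 1.0 equiv H2; argon purge; then TsOH·H2O (30 mol %), 0 to 23 °C, 3 h; Et3N quench
Reagents that add atoms: none
Why: Homogeneous hydrogenation with RhCl(PPh3)3 saturates only the unhindered 1,1-disubstituted isopropenyl group, then the acid protonates C1 of the strained C1=C10 olefin and C5 of the facing C4=C5 olefin closes onto C10 in the crossed chair–chair conformer (both methyls on the β face, C6 and C7 substituents equatorial), a transannular cation–olefin cyclisation that sets 10β-CH3 and 5α-H (trans-decalin); loss of H-3 gives the trisubstituted olefin, the exocyclic isomer drains into it on standing, and the tetrasubstituted isomer is held back by allylic strain against the equatorial 6α-oxygen.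

**Step 5**
Reactants: 6 eudesm-3-en-6α-ol
Product: 8 eudesm-3-en-6β-ol (5R,6R,7S,10R), via eudesm-3-en-6-one 7 (not isolated)
Conditions: (COCl)2 (1.5 equiv), DMSO (3 equiv), CH2Cl2, −78 °C; Et3N (5 equiv), −78 to −50 °C; then LiBH(s-Bu)3 (6 equiv, THF), −78 °C, 2 h; H2O
Reagents that add atoms: none
Why: Swern oxidation followed by hydride addition in the same cold flask keeps the β,γ-unsaturated ketone 7 below −50 °C so that it neither conjugates nor epimerises at C5 or C7, and the bulky borohydride cannot pass the axial C10 methyl on the β face, so it attacks from the α face (steric approach control, equatorial attack) and gives the axial 6β-alcohol.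

**Step 6**
Reactants: 8 eudesm-3-en-6β-ol; 9 Meldrum's acid; 10 4-hydroxybenzaldehyde
Product: 12 6β-[(E)-p-coumaroyloxy]eudesm-3-ene (target), via eudesm-3-en-6β-yl hydrogen malonate 11 (not isolated)
Conditions: 9 (2 equiv), toluene, 110 °C, 5 h; then 10 (3 equiv), pyridine, piperidine (20 mol %), 80 °C, 16 h
Reagents that add atoms: Meldrum's acid, CC1(C)OC(=O)CC(=O)O1; 4-hydroxybenzaldehyde, O=Cc1ccc(O)cc1
Why: Heated Meldrum's acid acylates even very hindered alcohols (it works on tert-butanol) with loss of acetone, and the malonic half-ester then condenses with the aldehyde and decarboxylates under amine catalysis (Knoevenagel–Doebner reaction) to the E-cinnamate without phenol protection; no stereocentre is touched.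

**Compound list**
1 | (2E,6E)-farnesol | OC/C=C(C)/CC/C=C(C)/CCC=C(C)C | starting material
2 | (2E,6E)-farnesal | O=C/C=C(C)/CC/C=C(C)/CCC=C(C)C | intermediate
3 | (2E,6E)-10-chloro-3,7,11-trimethyldodeca-2,6,11-trienal, racemic at C10 | O=C/C=C(C)/CC/C=C(C)/CCC(Cl)C(C)=C | intermediate
4 | (6R,7S)-germacra-1(10)E,4E,11-trien-6α-ol (7β-isopropenyl) | C/C1=C\[C@@H](O)[C@H](C(C)=C)CC/C(C)=C/CC1 | intermediate
5 | (6S,7S)-germacra-1(10)E,4E-dien-6α-ol (7β-isopropyl) | C/C1=C\[C@@H](O)[C@H](C(C)C)CC/C(C)=C/CC1 | intermediate (not isolated)
6 | (5R,6S,7S,10R)-eudesm-3-en-6α-ol | CC1=CCC[C@]2(C)CC[C@@H](C(C)C)[C@H](O)[C@@H]12 | intermediate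
7 | (5R,7S,10R)-eudesm-3-en-6-one | CC1=CCC[C@]2(C)CC[C@@H](C(C)C)C(=O)[C@@H]12 | intermediate (not isolated)
8 | (5R,6R,7S,10R)-eudesm-3-en-6β-ol | CC1=CCC[C@]2(C)CC[C@@H](C(C)C)[C@@H](O)[C@@H]12 | intermediate
9 | Meldrum's acid (2,2-dimethyl-1,3-dioxane-4,6-dione) | CC1(C)OC(=O)CC(=O)O1 | starting material
10 | 4-hydroxybenzaldehyde | O=Cc1ccc(O)cc1 | starting material
11 | eudesm-3-en-6β-yl hydrogen malonate | CC1=CCC[C@]2(C)CC[C@@H](C(C)C)[C@@H](OC(=O)CC(=O)O)[C@@H]12 | intermediate (not isolated)
12 | (5R,6R,7S,10R)-eudesm-3-en-6β-yl (E)-3-(4-hydroxyphenyl)prop-2-enoate | CC1=CCC[C@]2(C)CC[C@@H](C(C)C)[C@@H](OC(=O)/C=C/c3ccc(O)cc3)[C@@H]12 | target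

**Step count**
Total steps: 6. Longest linear sequence: 6 (1 → 12).

**Steps most likely to fail**

Step 3. The risks are ring strain, oligomerisation, and an untested ee on a β,β-disubstituted enal. The fallback replaces chromium radical chemistry with a closed-shell boron route. It sets out from 3. Pd2(dba)3-catalysed borylation of the allylic chloride with B2pin2 (THF, 23 °C) gives the linear allylboronate (2E,6E,10E)-3,7,11-trimethyl-12-(4,4,5,5-tetramethyl-1,3,2-dioxaborolan-2-yl)dodeca-2,6,10-trienal F1. F1 is added slowly to (S)-3,3′-bis(2,4,6-triisopropylphenyl)-1,1′-binaphthalene-2,2′-diyl hydrogen phosphate (10 mol %) in toluene at −30 to 0 °C. The acid-activated E-boronate adds through a chair transition state (anti, Si face). Hydrolysis of the borate comes back to the route at 4.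

Step 4. Three things can go wrong:
- The strained ring olefins may take up hydrogen.
- The Δ3/Δ4(15) ratio may not converge under acid.
- A hydride-shift path from the C4 cation can lead to the saturated 6-ketone.

The fallback sets out from 5, now isolated after the hydrogenation. The cyclisation is run under purely kinetic conditions (TsOH·H2O 2 mol %, CH2Cl2, −40 °C, Et3N quench) and the olefin mixture is accepted. The exocyclic isomer eudesm-4(15)-en-6α-ol F2 is then moved into the ring by a radical process instead of a cationic one. This is hydrogen-atom-transfer isomerisation with [Co(salen)Cl] (salen = N,N′-bis(3,5-di-tert-butylsalicylidene)ethane-1,2-diaminate, 5 mol %) and PhSiH3 (10 mol %) in benzene. Reversible H-atom addition to the CH2 terminus gives the C4 radical, and cobalt takes back the more accessible H-3. This comes back to the route at 6.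

Step 5. The double bond of 7 may migrate into conjugation, and the flanked ketone may reduce slowly. The fallback inverts C6 one stage earlier, on the macrocycle, where the ketone is already a conjugated enone and cannot deconjugate. It sets out from 5 (isolated). MnO2 in CH2Cl2 gives (7S)-germacra-1(10)E,4E-dien-6-one F3. i-Bu2AlH in toluene at −78 °C adds 1,2 from the periphery of the α face, since both ring methyls stand on the β face, and gives (6R,7S)-germacra-1(10)E,4E-dien-6β-ol F4. TsOH·H2O (10 mol %) in CH2Cl2 at 0 °C then closes C5–C10 through the same chair–chair conformer, now with an axial oxygen. The isopropyl group, which stays equatorial, decides the face. This comes back to the route at 8.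

**Further compounds**
F1 | step 3 | (2E,6E,10E)-3,7,11-trimethyl-12-(4,4,5,5-tetramethyl-1,3,2-dioxaborolan-2-yl)dodeca-2,6,10-trienal | O=C/C=C(C)/CC/C=C(C)/CC/C=C(C)/CB1OC(C)(C)C(C)(C)O1
F2 | step 4 | eudesm-4(15)-en-6α-ol (5α-H, 7β-isopropyl, 10β-methyl) | C=C1CCC[C@]2(C)CC[C@@H](C(C)C)[C@H](O)[C@@H]12
F3 | step 5 | (7S)-germacra-1(10)E,4E-dien-6-one | C/C1=C\C(=O)[C@H](C(C)C)CC/C(C)=C/CC1
F4 | step 5 | (6R,7S)-germacra-1(10)E,4E-dien-6β-ol | C/C1=C\[C@H](O)[C@H](C(C)C)CC/C(C)=C/CC1
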